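Reagent at 5.00 times the substrate charge makes substrate the limiting reagent, so I write the balance from its side. I assume one reagent goes per product. Turning the whole substrate charge into product then uses a share of the reagent charge that I call the draw, 0.200, and the reagent left as a fraction of its charge is one minus the product fraction times the draw.

| flask | substrate | reagent | free catalyst | temperature | remark | time |
|---|---|---|---|---|---|---|
| north | 20 mM | 100 mM | 2 mM | 0 °C | the very flask that is asked about, followed so far |  |
| north-east | 20 mM | 100 mM | 2 mM | 6 °C | run made earlier |  |
| flask | 20 mM | 100 mM | 2.0 mM | 0 °C |  | 8.0 d |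

- north (time / d: product / %, substrate / %): 0.417: 38.3, 59.7; 1.25: 58.9, 40.1; 2.00: 66.9, 32.9; 3.00: 72.7, 26.4; 5.00: 79.0, 19.6
- north-east (time / d: product / %, substrate / %): 0.417: 40.4, 58.5; 1.25: 58.0, 41.4; 2.00: 64.2, 34.8; 3.00: 70.1, 29.6; 5.00: 76.2, 23.1

(scatter of a reading: 0.3 percentage points)

- Sunday's: at 8.0 d add reagent, 100 % of the amount charged, then wait 8.0 d
- Tuesday's: at 8.0 d add free catalyst, 50.0 % of the amount charged, then wait 8.0 d
- Saturday's: at 8.0 d raise the temperature by 20 K, then wait 8.0 d
- Thursday's: change nothing and wait 8.0 d more
- Monday's: at 8.0 d take out 90 % of the product then present, then wait 8.0 d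

- product taken out counts as made
- the numbers in the tables scatter with a standard deviation of 0.3 percentage points
- additions bring no volume worth counting

1. product, in percent of the substrate first charged, at 8.0 d
2. what to do for the largest gain in product; "none" if nothing gains more than 2 percentage points (Sunday's / Tuesday's / Saturday's / Thursday's / Monday's / none)
3. product present, with what was taken out counted in, in percent of the substrate first charged, after Thursday's
4. product present, with what was taken out counted in, in percent of the substrate first charged, after Monday's

In the north run the product leaves the origin at a chord of 0.918 /d up to the first reading. It crosses the substrate before 1.25 d, and the knee lies there too. Between the last two readings its slope is 0.0315 /d, a fall by a factor of 29.1. At 5.00 d the draw leaves 0.842 of the reagent. Substrate times reagent has then fallen by a factor of 3.34, which is less than the fall in slope. So I read the remainder as lost catalyst activity, with about 0.115 of it left.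

The warmer north-east run leads at first, 40.4 % against 38.3 %, and trails at the end, 76.2 % against 79.0 %. Over the last two readings the substrate of the north run falls as one over time to the power 0.583, so these readings show no flat level yet. I extend this and reckon substrate at 0.149 of its charge at 8.0 d, which gives me 83.7 % of product there and 88.7 % after Thursday's. The draw then leaves 0.833 of the reagent. Sunday's multiplies the reagent by 2.20, whereas Tuesday's multiplies the activity, taken at its value from 5.00 d, by about 5.36, which is more, so I back Tuesday's.

The forecast differs from me: it gives 83.2 %, 85.2 % after Thursday's and 92 % after Monday's, and it chooses Monday's, saying “Monday's narrowly beats Tuesday's, but the call is uncertain”.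

The flask gives 84.6 %, 90.2 % after Thursday's and 91.4 % after Monday's. The largest gain is Tuesday's, 12 percentage points against 7.8 points for Sunday's. At 8.00 d the flask holds 93.9 % of its catalyst as spent catalyst. From the product, the draw puts the reagent left at 83.1 %, and the flask has 83.0 % of its charged reagent still free.

    2 free catalyst → spent catalyst (k = 113 /M/h, Ea = 54.0 kJ/mol)
    reagent + catalyst intermediate A ⇌ catalyst intermediate B (K = 4.10 /M, k = 36.2 /M/h, Ea = 58.0 kJ/mol, ΔH = 3.00 kJ/mol)
    catalyst intermediate C ⇌ free catalyst + product (K = 0.0111 M, k = 111 /h, Ea = 81.0 kJ/mol, ΔH = −2.00 kJ/mol)
    substrate + free catalyst ⇌ catalyst intermediate A (K = 36.2 /M, k = 202 /M/h, Ea = 64.0 kJ/mol, ΔH = −49.0 kJ/mol)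
    catalyst intermediate B → catalyst intermediate C (k = 228 /h, Ea = 66.0 kJ/mol)
    (constants at 0 °C)

The neighbour charged with 25 mM of reagent has a draw of 0.800, so its product of 43.7 % should leave 65.0 % of its reagent. The computed neighbour has 65 % of its charged reagent still unbound.

The numbers in the tables were computed for substances that don't exist, noise included.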